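The decalin is cut by a retro-Diels–Alder across ring A: C5–C10 (the ring-fusion bond) and C3–C4. The key step, a Lewis-acid-promoted intramolecular Diels–Alder reaction, closes rings A and B in one operation and sets C4, C5 and C10 from the single C9 stereocentre. It exploits the quaternary C4 of ring A, which carries an oxidised carbon (C18) and sits next to oxygenated C3: C4=C5 becomes an (E)-2-methylenal dienophile and C10=C1–C2=C3 a 1-boryl diene whose boron is later turned into the C3 oxygen. The precursor is an acyclic trienal, tethered through C6–C9, that already carries the C8 methylene and the protected side chain.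

Key step: step 14

Remark: labdane numbering is used for skeleton and positions only (ring A = C1–C5 + C10; ring B = C5–C10; C17 = methylene carbon on C8; C18 = oxygenated carbon on C4; C19 = methyl on C4; C20 = methyl on C10; C11–C16 = side chain); configurations are those of the SMILES. TBS = tert-butyldimethylsilyl, TES = triethylsilyl, Bpin = 4,4,5,5-tetramethyl-1,3,2-dioxaborolan-2-yl, Sc = (3Z)-5-(TBS-oxy)-3-[(TBS-oxy)methyl]pent-3-en-1-yl.

Step 1
Reactants: 1 but-3-en-1-ylmagnesium bromide; 2 dimethyl but-2-ynedioate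
Product: 5 dimethyl (2Z)-2-(but-3-en-1-yl)but-2-enedioate, via but-3-en-1-ylcopper 3 (not isolated), via alkenylcopper syn-adduct 4 (not isolated)
Conditions: CuBr·SMe2 (1.1 equiv), THF, −40 °C; then 2, −78 °C; aq NH4Cl at −78 °C
Reagents that add atoms: none
Why: Syn-carbocupration of the ynedioate (organocopper conjugate addition) and protonation of the alkenylcopper with retention at −78 °C should give the maleate, in which the two esters (later C15 and C16) are cis.

Step 2
Reactants: 5 dimethyl (2Z)-2-(but-3-en-1-yl)but-2-enedioate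
Product: 6 (2Z)-2-(but-3-en-1-yl)but-2-ene-1,4-diol
Conditions: iBu2AlH (5 equiv), CH2Cl2, −78 → 0 °C; aq potassium sodium tartrate
Reagents that add atoms: none
Why: 1,2-Reduction of both esters by the aluminium hydride should give the diol without touching the Z double bond.

Step 3
Reactants: 6 (2Z)-2-(but-3-en-1-yl)but-2-ene-1,4-diol
Product: 7 (2Z)-2-(but-3-en-1-yl)-1,4-bis(TBS-oxy)but-2-ene
Conditions: TBSCl (2.4 equiv), imidazole, DMF, 23 °C
Reagents that add atoms: tert-butyldimethylsilyl chloride, CC(C)(C)[Si](C)(C)Cl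
Why: Standard silylation of the two primary allylic hydroxyls.

Step 4
Reactants: 7 (2Z)-2-(but-3-en-1-yl)-1,4-bis(TBS-oxy)but-2-ene; 8 methacrolein
Product: 9 (2E,6Z)-8-(TBS-oxy)-6-[(TBS-oxy)methyl]-2-methylocta-2,6-dienal
Conditions: 8 (10 equiv), RuCl2(H2IMes)(=CH-C6H4-2-OiPr) (second-generation Hoveyda–Grubbs catalyst, 5 mol %), CH2Cl2, 40 °C
Reagents that add atoms: none
Why: Olefin cross-metathesis of the terminal alkene with excess methacrolein should give the thermodynamically favoured (E)-2-methylenal, the hindered trisubstituted alkene taking no part.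

Step 5
Reactants: 9 (2E,6Z)-8-(TBS-oxy)-6-[(TBS-oxy)methyl]-2-methylocta-2,6-dienal; 10 ethynyltrimethylsilane
Product: 12 (3S,4E,8Z)-10-(TBS-oxy)-8-[(TBS-oxy)methyl]-4-methyl-1-(trimethylsilyl)deca-4,8-dien-1-yn-3-ol, via methyl[(trimethylsilyl)ethynyl]zinc 11 (not isolated)
Conditions: 10 (3 equiv), Me2Zn (3 equiv), (R,R)-ProPhenol (20 mol %; the ligand antipode that gives the 3S alcohol is used), Ph3P=O (40 mol %), toluene, 4 °C; aq NH4Cl
Reagents that add atoms: none
Why: Zinc-alkynylide 1,2-addition to the enal under ProPhenol–dizinc catalysis (asymmetric alkynylation); the chiral pocket delivers the alkynyl group to one carbonyl face and sets the carbinol (labdane C1) as S, the centre that relays chirality to C9.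

Step 6
Reactants: 12 (3S,4E,8Z)-10-(TBS-oxy)-8-[(TBS-oxy)methyl]-4-methyl-1-(trimethylsilyl)deca-4,8-dien-1-yn-3-ol; 13 triethyl orthoacetate
Product: 15 ethyl (3R,4E)-4-methyl-3-Sc-7-(trimethylsilyl)hept-4-en-6-ynoate, via 1-ethoxyvinyl ether of 12 14 (not isolated)
Conditions: 13 (8 equiv), EtCO2H (5 mol %), xylene, 135 °C, EtOH distilled off
Reagents that add atoms: none
Why: Johnson–Claisen rearrangement through a chair transition state with the alkynyl group pseudo-equatorial: the C–O stereocentre is transferred suprafacially to C9 (3R in 15), the new C1=C10 bond is E with the C20 methyl cis to the alkyne, and the silyl cap disfavours reaction through the propargyl arm.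

Step 7
Reactants: 15 ethyl (3R,4E)-4-methyl-3-Sc-7-(trimethylsilyl)hept-4-en-6-ynoate
Product: 18 ethyl (4E)-4-methyl-2-methylidene-3-Sc-7-(trimethylsilyl)hept-4-en-6-ynoate (C3 arrangement as in 15), via Mannich base 16 (not isolated), via trimethylammonium iodide 17 (not isolated)
Conditions: LiN(iPr)2, THF, −78 °C; CH2=NMe2+ I−, −78 → 23 °C; then MeI, MeOH, 23 °C; then aq NaHCO3, CH2Cl2, 23 °C
Reagents that add atoms: N,N-dimethylmethyleneiminium iodide (Eschenmoser's salt), C=[N+](C)C.[I-]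
Why: Ester-enolate Mannich reaction, N-methylation and base-induced loss of trimethylamine (α-methylenation) should install the carbon that becomes C7 without touching C9.

Step 8
Reactants: 18 ethyl (4E)-4-methyl-2-methylidene-3-Sc-7-(trimethylsilyl)hept-4-en-6-ynoate
Product: 19 (4E)-4-methyl-2-methylidene-3-Sc-7-(trimethylsilyl)hept-4-en-6-yn-1-ol
Conditions: iBu2AlH (2.5 equiv), CH2Cl2, −78 °C; aq potassium sodium tartrate
Reagents that add atoms: none
Why: 1,2-Reduction of the α-methylene ester by the aluminium hydride should give the 2-substituted allylic alcohol.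

Step 9
Reactants: 19 (4E)-4-methyl-2-methylidene-3-Sc-7-(trimethylsilyl)hept-4-en-6-yn-1-ol; 13 triethyl orthoacetate
Product: 21 ethyl (6E)-6-methyl-4-methylidene-5-Sc-9-(trimethylsilyl)non-6-en-8-ynoate, via 1-ethoxyvinyl ether of 19 20 (not isolated)
Conditions: 13 (8 equiv), EtCO2H (5 mol %), xylene, 135 °C
Reagents that add atoms: none
Why: A second Johnson–Claisen rearrangement transposes the allyl unit, so that the former carbinol carbon becomes the C17 methylene and the chain grows by C6–C5 as an ester; no stereocentre is formed.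

Step 10
Reactants: 21 ethyl (6E)-6-methyl-4-methylidene-5-Sc-9-(trimethylsilyl)non-6-en-8-ynoate
Product: 22 ethyl (6E)-6-methyl-4-methylidene-5-Sc-non-6-en-8-ynoate
Conditions: K2CO3 (0.3 equiv), EtOH, 23 °C
Reagents that add atoms: none
Why: Base-catalysed protodesilylation of the alkynylsilane; ethanol avoids ester exchange and the TBS ethers are stable.

Step 11
Reactants: 22 ethyl (6E)-6-methyl-4-methylidene-5-Sc-non-6-en-8-ynoate
Product: 23 ethyl (6E,8E)-9-Bpin-6-methyl-4-methylidene-5-Sc-nona-6,8-dienoate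
Conditions: HBpin (1.3 equiv), Cp2Zr(H)Cl (10 mol %), Et3N (10 mol %), CH2Cl2, 40 °C
Reagents that add atoms: pinacolborane, [H]B1OC(C)(C)C(C)(C)O1
Why: Zirconium-catalysed hydroboration (hydrozirconation, then transfer to boron) adds H–B syn and anti-Markovnikov to the terminal alkyne and should give the E,E-dienylboronate with the ester and other alkenes untouched.

Step 12
Reactants: 23 ethyl (6E,8E)-9-Bpin-6-methyl-4-methylidene-5-Sc-nona-6,8-dienoate
Product: 24 (6E,8E)-9-Bpin-6-methyl-4-methylidene-5-Sc-nona-6,8-dienal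
Conditions: iBu2AlH (1.1 equiv), CH2Cl2, −78 °C; MeOH, then aq potassium sodium tartrate
Reagents that add atoms: none
Why: Partial reduction of the ester to the aldehyde through the aluminium hemiacetal that is stable at −78 °C.

Step 13
Reactants: 24 (6E,8E)-9-Bpin-6-methyl-4-methylidene-5-Sc-nona-6,8-dienal; 25 2-(triphenylphosphoranylidene)propanal
Product: 26 (2E,8E,10E)-11-Bpin-2,8-dimethyl-6-methylidene-7-Sc-undeca-2,8,10-trienal
Conditions: 25 (1.5 equiv), CH2Cl2, 40 °C
Reagents that add atoms: none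
Why: Wittig olefination with the stabilised ylide should give the E enal (formyl trans to the chain), the dienophile geometry that the cycloaddition needs.

Step 14
Reactants: 26 (2E,8E,10E)-11-Bpin-2,8-dimethyl-6-methylidene-7-Sc-undeca-2,8,10-trienal
Product: 27 3-Bpin-15,16-bis(TBS-oxy)labda-1,8(17),13Z-trien-18-al (trans-decalin; C3–B and C4–CHO cis to H-5; C19 methyl and C11 cis to the C20 methyl)
Conditions: Me2AlCl (1.2 equiv), CH2Cl2 (0.01 M), −78 → −20 °C; aq potassium sodium tartrate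
Reagents that add atoms: none
Why: Me2AlCl binds the formyl oxygen and the (E)-2-methylenal (C4=C5) undergoes a concerted but asynchronous intramolecular Diels–Alder reaction with the 1-boryl diene (C10=C1–C2=C3), C5–C10 being the more advanced bond in the transition state; the closest known reaction type is the Lewis-acid-promoted intramolecular Diels–Alder reaction of 2-methyldeca-2,7,9-trienals, together with Diels–Alder reactions of 1-boryl-1,3-dienes. Ring B closes through the four-carbon tether C6–C9 in the fused mode by formation of C5–C10, and ring A closes as the new cyclohexene by the [4+2] bond pair C5–C10 and C3–C4. C4 and C5 are fixed relative to each other by the E geometry of the dienophile (suprafacial addition: formyl cis to H-5, C19 methyl cis to C6). C10 and C3 follow from the E,E diene (tether outside, C20 methyl inside, boron outside) combined with the endo orientation of the aluminium-bound formyl group, which gives the trans ring fusion (H-5 anti to C20) and puts the C3–B bond cis to the formyl group. The absolute sense comes from C9, whose side chain takes the pseudo-equatorial position of the chair-like tether so that C11 ends up cis to C20. The step needs endo over exo selectivity, π-facial selectivity and chemoselectivity for the diene over the C8 methylene; these are secured by Lewis-acid activation of the enal at low temperature, by the C9 stereocentre and by the higher nucleophilicity of the conjugated diene, while high dilution suppresses intermolecular allylboration of the product aldehyde.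

Step 15
Reactants: 27 3-Bpin-15,16-bis(TBS-oxy)labda-1,8(17),13Z-trien-18-al
Product: 29 15,16-bis(TBS-oxy)labda-1,8(17),13Z-triene-3,18-diol (3-OH axial and cis to H-5), via 18-hydroxy allylboronate 28 (not isolated)
Conditions: NaBH4, THF/MeOH, 0 °C; then 3 M NaOH, 30% H2O2, 0 → 23 °C
Reagents that add atoms: hydrogen peroxide, OO
Why: Borohydride reduction of the aldehyde, then oxidation of the allylic C–B bond with retention and without allylic shift (1,2-migration from boron to oxygen), should give the 3,18-diol.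

Step 16
Reactants: 29 15,16-bis(TBS-oxy)labda-1,8(17),13Z-triene-3,18-diol
Product: 30 15,16,18-tris(TBS-oxy)labda-1,8(17),13Z-trien-3-ol
Conditions: TBSCl (1.1 equiv), imidazole, CH2Cl2, 0 °C
Reagents that add atoms: tert-butyldimethylsilyl chloride, CC(C)(C)[Si](C)(C)Cl
Why: Silylation is expected to be selective for the primary C18 hydroxyl over the axial secondary allylic C3 hydroxyl flanked by the quaternary C4.

Step 17
Reactants: 30 15,16,18-tris(TBS-oxy)labda-1,8(17),13Z-trien-3-ol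
Product: 31 15,16,18-tris(TBS-oxy)labda-1,8(17),13Z-trien-3-one
Conditions: Dess–Martin periodinane, CH2Cl2, 23 °C
Reagents that add atoms: none
Why: Dess–Martin oxidation of the allylic alcohol gives the 1-en-3-one and erases the temporary C3 stereocentre.

Step 18
Reactants: 31 15,16,18-tris(TBS-oxy)labda-1,8(17),13Z-trien-3-one
Product: 32 3-(TES-oxy)-15,16,18-tris(TBS-oxy)labda-2,8(17),13Z-triene
Conditions: [(Ph3P)CuH]6 (0.4 equiv), Et3SiCl (3 equiv), THF/benzene, 23 °C
Reagents that add atoms: chlorotriethylsilane, CC[Si](Cl)(CC)CC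
Why: Conjugate reduction of the enone by the copper hydride and O-silylation of the enolate (reductive silylation) should give the regiodefined C2=C3 silyl enol ether without touching or isomerising the isolated alkenes.

Step 19
Reactants: 32 3-(TES-oxy)-15,16,18-tris(TBS-oxy)labda-2,8(17),13Z-triene
Product: 34 2-(TES-oxy)-15,16,18-tris(TBS-oxy)labda-8(17),13Z-dien-3-one (C2–O equatorial and cis to H-5), via silyloxy epoxide 33 (not isolated)
Conditions: mCPBA (1.05 equiv), NaHCO3, CH2Cl2, −30 → 0 °C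
Reagents that add atoms: 3-chloroperoxybenzoic acid, OOC(=O)c1cccc(Cl)c1
Why: Rubottom oxidation: the electron-rich enol ether is epoxidised from the face of H-5 (anti to the axial C19 and C20 methyls) and 1,4-silyl migration opens the epoxide to the equatorial 2-silyloxy 3-ketone.

Step 20
Reactants: 34 2-(TES-oxy)-15,16,18-tris(TBS-oxy)labda-8(17),13Z-dien-3-one
Product: 35 2-(TES-oxy)-15,16,18-tris(TBS-oxy)labda-8(17),13Z-dien-3-ol (3-OH equatorial; trans to the C2 oxygen)
Conditions: NaBH4, MeOH/CH2Cl2, −40 → −20 °C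
Reagents that add atoms: none
Why: Carbonyl reduction with axial hydride delivery from the face of H-5 (the other face is blocked by the axial C19 methyl) should give the equatorial 3-OH trans to the C2 oxygen, as in related 2,3-dioxygenated 4,4-disubstituted decalins.

Step 21
Reactants: 35 2-(TES-oxy)-15,16,18-tris(TBS-oxy)labda-8(17),13Z-dien-3-ol; 36 angelic acid
Product: 38 2-(TES-oxy)-15,16,18-tris(TBS-oxy)labda-8(17),13Z-dien-3-yl (2Z)-2-methylbut-2-enoate, via angelic 2,4,6-trichlorobenzoic anhydride 37 (not isolated)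
Conditions: 36 (3 equiv), 2,4,6-trichlorobenzoyl chloride (3 equiv), Et3N, toluene, 23 °C; then 35, 80 °C
Reagents that add atoms: none
Why: Yamaguchi-type esterification through the mixed anhydride without a nucleophilic catalyst, conditions under which the Z geometry of the angeloyl group is expected to survive, acylates the only free hydroxyl (C3).

Step 22
Reactants: 38 2-(TES-oxy)-15,16,18-tris(TBS-oxy)labda-8(17),13Z-dien-3-yl (2Z)-2-methylbut-2-enoate
Product: 39 (2S,3S,4S,5S,9R,10S)-2,15,16,18-tetrahydroxylabda-8(17),13Z-dien-3-yl (2Z)-2-methylbut-2-enoate (CNP0324138.1)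
Conditions: HF·pyridine, pyridine/THF, 0 → 23 °C
Reagents that add atoms: none
Why: Fluoride-mediated cleavage of the four silyl ethers under weakly acidic conditions that should neither move nor isomerise the angelate.

Compound list
1 | but-3-en-1-ylmagnesium bromide | C=CCC[Mg]Br | starting material
2 | dimethyl but-2-ynedioate | COC(=O)C#CC(=O)OC | starting material
3 | but-3-en-1-ylcopper | C=CCC[Cu] | intermediate
4 | alkenylcopper syn-adduct (copper cis to the butenyl group) | COC(=O)/C([Cu])=C(/CCC=C)C(=O)OC | intermediate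
5 | dimethyl (2Z)-2-(but-3-en-1-yl)but-2-enedioate | COC(=O)/C=C(/CCC=C)C(=O)OC | intermediate
6 | (2Z)-2-(but-3-en-1-yl)but-2-ene-1,4-diol | OC/C=C(/CCC=C)CO | intermediate
7 | (2Z)-2-(but-3-en-1-yl)-1,4-bis(TBS-oxy)but-2-ene | CC(C)(C)[Si](C)(C)OC/C=C(/CCC=C)CO[Si](C)(C)C(C)(C)C | intermediate
8 | methacrolein | C=C(C)C=O | starting material
9 | (2E,6Z)-8-(TBS-oxy)-6-[(TBS-oxy)methyl]-2-methylocta-2,6-dienal | O=C/C(C)=C/CC/C(=C/CO[Si](C)(C)C(C)(C)C)CO[Si](C)(C)C(C)(C)C | intermediate
10 | ethynyltrimethylsilane | C#C[Si](C)(C)C | starting material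
11 | methyl[(trimethylsilyl)ethynyl]zinc | C[Zn]C#C[Si](C)(C)C | intermediate
12 | (3S,4E,8Z)-10-(TBS-oxy)-8-[(TBS-oxy)methyl]-4-methyl-1-(trimethylsilyl)deca-4,8-dien-1-yn-3-ol | C[Si](C)(C)C#C[C@@H](O)/C(C)=C/CC/C(=C/CO[Si](C)(C)C(C)(C)C)CO[Si](C)(C)C(C)(C)C | intermediate
13 | triethyl orthoacetate | CCOC(C)(OCC)OCC | starting material
14 | 1-ethoxyvinyl ether of 12 (mixed ketene acetal) | C[Si](C)(C)C#C[C@@H](OC(=C)OCC)/C(C)=C/CC/C(=C/CO[Si](C)(C)C(C)(C)C)CO[Si](C)(C)C(C)(C)C | intermediate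
15 | ethyl (3R,4E)-4-methyl-3-Sc-7-(trimethylsilyl)hept-4-en-6-ynoate | C[Si](C)(C)C#C/C=C(C)/[C@@H](CC(=O)OCC)CC/C(=C/CO[Si](C)(C)C(C)(C)C)CO[Si](C)(C)C(C)(C)C | intermediate
16 | Mannich base: 2-[(dimethylamino)methyl] derivative of 15 (C2 epimers) | C[Si](C)(C)C#C/C=C(C)/[C@@H](C(CN(C)C)C(=O)OCC)CC/C(=C/CO[Si](C)(C)C(C)(C)C)CO[Si](C)(C)C(C)(C)C | intermediate
17 | trimethylammonium iodide of 16 | C[Si](C)(C)C#C/C=C(C)/[C@@H](C(C[N+](C)(C)C)C(=O)OCC)CC/C(=C/CO[Si](C)(C)C(C)(C)C)CO[Si](C)(C)C(C)(C)C.[I-] | intermediate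
18 | ethyl (4E)-4-methyl-2-methylidene-3-Sc-7-(trimethylsilyl)hept-4-en-6-ynoate | C[Si](C)(C)C#C/C=C(C)/[C@@H](C(=C)C(=O)OCC)CC/C(=C/CO[Si](C)(C)C(C)(C)C)CO[Si](C)(C)C(C)(C)C | intermediate
19 | (4E)-4-methyl-2-methylidene-3-Sc-7-(trimethylsilyl)hept-4-en-6-yn-1-ol | C[Si](C)(C)C#C/C=C(C)/[C@@H](C(=C)CO)CC/C(=C/CO[Si](C)(C)C(C)(C)C)CO[Si](C)(C)C(C)(C)C | intermediate
20 | 1-ethoxyvinyl ether of 19 (mixed ketene acetal) | C[Si](C)(C)C#C/C=C(C)/[C@@H](C(=C)COC(=C)OCC)CC/C(=C/CO[Si](C)(C)C(C)(C)C)CO[Si](C)(C)C(C)(C)C | intermediate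
21 | ethyl (6E)-6-methyl-4-methylidene-5-Sc-9-(trimethylsilyl)non-6-en-8-ynoate | C[Si](C)(C)C#C/C=C(C)/[C@@H](C(=C)CCC(=O)OCC)CC/C(=C/CO[Si](C)(C)C(C)(C)C)CO[Si](C)(C)C(C)(C)C | intermediate
22 | ethyl (6E)-6-methyl-4-methylidene-5-Sc-non-6-en-8-ynoate | C#C/C=C(C)/[C@@H](C(=C)CCC(=O)OCC)CC/C(=C/CO[Si](C)(C)C(C)(C)C)CO[Si](C)(C)C(C)(C)C | intermediate
23 | ethyl (6E,8E)-9-Bpin-6-methyl-4-methylidene-5-Sc-nona-6,8-dienoate | CC1(C)OB(OC1(C)C)/C=C/C=C(C)/[C@@H](C(=C)CCC(=O)OCC)CC/C(=C/CO[Si](C)(C)C(C)(C)C)CO[Si](C)(C)C(C)(C)C | intermediate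
24 | (6E,8E)-9-Bpin-6-methyl-4-methylidene-5-Sc-nona-6,8-dienal | CC1(C)OB(OC1(C)C)/C=C/C=C(C)/[C@@H](C(=C)CCC=O)CC/C(=C/CO[Si](C)(C)C(C)(C)C)CO[Si](C)(C)C(C)(C)C | intermediate
25 | 2-(triphenylphosphoranylidene)propanal | CC(C=O)=P(c1ccccc1)(c1ccccc1)c1ccccc1 | starting material
26 | (2E,8E,10E)-11-Bpin-2,8-dimethyl-6-methylidene-7-Sc-undeca-2,8,10-trienal | CC1(C)OB(OC1(C)C)/C=C/C=C(C)/[C@@H](C(=C)CC/C=C(\C)C=O)CC/C(=C/CO[Si](C)(C)C(C)(C)C)CO[Si](C)(C)C(C)(C)C | intermediate
27 | 3-Bpin-15,16-bis(TBS-oxy)labda-1,8(17),13Z-trien-18-al (trans-decalin; B and CHO cis to H-5) | C=C1CC[C@H]2[C@@](C)(C=C[C@H](B3OC(C)(C)C(C)(C)O3)[C@]2(C)C=O)[C@@H]1CC/C(=C/CO[Si](C)(C)C(C)(C)C)CO[Si](C)(C)C(C)(C)C | intermediate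
28 | 3-Bpin-15,16-bis(TBS-oxy)labda-1,8(17),13Z-trien-18-ol | C=C1CC[C@H]2[C@@](C)(C=C[C@H](B3OC(C)(C)C(C)(C)O3)[C@]2(C)CO)[C@@H]1CC/C(=C/CO[Si](C)(C)C(C)(C)C)CO[Si](C)(C)C(C)(C)C | intermediate
29 | 15,16-bis(TBS-oxy)labda-1,8(17),13Z-triene-3,18-diol (3-OH axial; cis to H-5) | C=C1CC[C@H]2[C@@](C)(C=C[C@H](O)[C@]2(C)CO)[C@@H]1CC/C(=C/CO[Si](C)(C)C(C)(C)C)CO[Si](C)(C)C(C)(C)C | intermediate
30 | 15,16,18-tris(TBS-oxy)labda-1,8(17),13Z-trien-3-ol | C=C1CC[C@H]2[C@@](C)(C=C[C@H](O)[C@]2(C)CO[Si](C)(C)C(C)(C)C)[C@@H]1CC/C(=C/CO[Si](C)(C)C(C)(C)C)CO[Si](C)(C)C(C)(C)C | intermediate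
31 | 15,16,18-tris(TBS-oxy)labda-1,8(17),13Z-trien-3-one | C=C1CC[C@H]2[C@@](C)(C=CC(=O)[C@]2(C)CO[Si](C)(C)C(C)(C)C)[C@@H]1CC/C(=C/CO[Si](C)(C)C(C)(C)C)CO[Si](C)(C)C(C)(C)C | intermediate
32 | 3-(TES-oxy)-15,16,18-tris(TBS-oxy)labda-2,8(17),13Z-triene | C=C1CC[C@H]2[C@@](C)(CC=C(O[Si](CC)(CC)CC)[C@]2(C)CO[Si](C)(C)C(C)(C)C)[C@@H]1CC/C(=C/CO[Si](C)(C)C(C)(C)C)CO[Si](C)(C)C(C)(C)C | intermediate
33 | 2,3-epoxide of 32 (epoxide oxygen cis to H-5) | C=C1CC[C@H]2[C@@](C)(C[C@@H]3O[C@]3(O[Si](CC)(CC)CC)[C@]2(C)CO[Si](C)(C)C(C)(C)C)[C@@H]1CC/C(=C/CO[Si](C)(C)C(C)(C)C)CO[Si](C)(C)C(C)(C)C | intermediate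
34 | 2-(TES-oxy)-15,16,18-tris(TBS-oxy)labda-8(17),13Z-dien-3-one (C2–O equatorial; cis to H-5) | C=C1CC[C@H]2[C@@](C)(C[C@H](O[Si](CC)(CC)CC)C(=O)[C@]2(C)CO[Si](C)(C)C(C)(C)C)[C@@H]1CC/C(=C/CO[Si](C)(C)C(C)(C)C)CO[Si](C)(C)C(C)(C)C | intermediate
35 | 2-(TES-oxy)-15,16,18-tris(TBS-oxy)labda-8(17),13Z-dien-3-ol (3-OH equatorial; trans to C2–O) | C=C1CC[C@H]2[C@@](C)(C[C@H](O[Si](CC)(CC)CC)[C@@H](O)[C@]2(C)CO[Si](C)(C)C(C)(C)C)[C@@H]1CC/C(=C/CO[Si](C)(C)C(C)(C)C)CO[Si](C)(C)C(C)(C)C | intermediate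
36 | angelic acid, (2Z)-2-methylbut-2-enoic acid | C/C=C(/C)C(=O)O | starting material
37 | angelic 2,4,6-trichlorobenzoic anhydride | C/C=C(/C)C(=O)OC(=O)c1c(Cl)cc(Cl)cc1Cl | intermediate
38 | 2-(TES-oxy)-15,16,18-tris(TBS-oxy)labda-8(17),13Z-dien-3-yl (2Z)-2-methylbut-2-enoate | C=C1CC[C@H]2[C@@](C)(C[C@H](O[Si](CC)(CC)CC)[C@@H](OC(=O)/C(C)=C\C)[C@]2(C)CO[Si](C)(C)C(C)(C)C)[C@@H]1CC/C(=C/CO[Si](C)(C)C(C)(C)C)CO[Si](C)(C)C(C)(C)C | intermediate
39 | (2S,3S,4S,5S,9R,10S)-2,15,16,18-tetrahydroxylabda-8(17),13Z-dien-3-yl (2Z)-2-methylbut-2-enoate (CNP0324138.1) | C=C1CC[C@H]2[C@@](C)(C[C@H](O)[C@@H](OC(=O)/C(C)=C\C)[C@]2(C)CO)[C@@H]1CC/C(=C/CO)CO | target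

Total step count: 22. Longest linear sequence: 22 steps (from 1 and 2 to 39; the route is fully linear).

Steps most likely to fail

1. Step 14 (key cycloaddition). The endo mode builds up the 1,3-diaxial contact between the C19 and C20 methyls, so endo control may erode and cis-fused material may form. The aluminium-activated enal may also be attacked by the C8 methylene in a cation–olefin cyclisation. The fallback sets out from 24 and replaces the formyl group by a larger, chelating acyl group. Horner–Wadsworth–Emmons olefination of 24 with 3-[2-(diethoxyphosphoryl)propanoyl]oxazolidin-2-one (LiCl, iPr2NEt, MeCN) should give the (E)-N-enoyl oxazolidinone F1. Me2AlCl (1.5 equiv, CH2Cl2, −30 °C) then chelates the imide; this dienophile is more reactive and its bulky acyl group is expected to avoid the position syn to C20, so the cycloaddition should give the trans-fused imide cycloadduct F2. Reductive removal of the oxazolidinone with LiBH4 (THF/MeOH) gives 28, which is oxidised as in step 15 to 29.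

2. Step 6 (first Johnson–Claisen). At 135 °C with acid, the doubly activated (allylic and propargylic) C–O bond may ionise and the carbinol configuration be lost before rearrangement, or the shift may run through the propargyl arm. The fallback sets out from 12 and uses an ester-enolate rearrangement at low temperature under basic conditions. Acetylation (Ac2O, pyridine) gives the acetate F3. Ireland–Claisen rearrangement (LiN(SiMe3)2, Me3SiCl, THF, −78 → 23 °C; aqueous work-up) through the same chair transition state should give the acid F4. Esterification (EtI, K2CO3, DMF) returns to 15.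

3. Step 21 (angeloylation). The activated angeloyl unit may isomerise from Z to E (tiglate), and acylation of the hindered C3 hydroxyl may be slow enough for silyl migration from O2 to O3 to compete. The fallback sets out from 35 and builds the Z double bond on the substrate. Coupling with 2-[bis(2,2,2-trifluoroethoxy)phosphoryl]propanoic acid (EDC·HCl, DMAP, CH2Cl2) gives the phosphonopropionate F5. Still–Gennari olefination (KN(SiMe3)2, 18-crown-6, THF, −78 °C, acetaldehyde) should give the Z ester 38.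

Further compounds
F1 | step 14 | 3-[(2E,8E,10E)-11-Bpin-2,8-dimethyl-6-methylidene-7-Sc-undeca-2,8,10-trienoyl]oxazolidin-2-one | CC1(C)OB(OC1(C)C)/C=C/C=C(C)/[C@@H](C(=C)CC/C=C(\C)C(=O)N1CCOC1=O)CC/C(=C/CO[Si](C)(C)C(C)(C)C)CO[Si](C)(C)C(C)(C)C
F2 | step 14 | imide cycloadduct: 27 with the C18 formyl group replaced by (2-oxooxazolidin-3-yl)carbonyl | C=C1CC[C@H]2[C@@](C)(C=C[C@H](B3OC(C)(C)C(C)(C)O3)[C@]2(C)C(=O)N4CCOC4=O)[C@@H]1CC/C(=C/CO[Si](C)(C)C(C)(C)C)CO[Si](C)(C)C(C)(C)C
F3 | step 6 | acetate of 12 | C[Si](C)(C)C#C[C@@H](OC(C)=O)/C(C)=C/CC/C(=C/CO[Si](C)(C)C(C)(C)C)CO[Si](C)(C)C(C)(C)C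
F4 | step 6 | (3R,4E)-4-methyl-3-Sc-7-(trimethylsilyl)hept-4-en-6-ynoic acid | C[Si](C)(C)C#C/C=C(C)/[C@@H](CC(=O)O)CC/C(=C/CO[Si](C)(C)C(C)(C)C)CO[Si](C)(C)C(C)(C)C
F5 | step 21 | 3-O-{2-[bis(2,2,2-trifluoroethoxy)phosphoryl]propanoyl} derivative of 35 | C=C1CC[C@H]2[C@@](C)(C[C@H](O[Si](CC)(CC)CC)[C@@H](OC(=O)C(C)P(=O)(OCC(F)(F)F)OCC(F)(F)F)[C@]2(C)CO[Si](C)(C)C(C)(C)C)[C@@H]1CC/C(=C/CO[Si](C)(C)C(C)(C)C)CO[Si](C)(C)C(C)(C)C
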